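## Structural features

The target joins two aromatic units through one oxygen: a coumarin (benzene ring A fused to an α-pyranone ring) with OMe at C6 and a free OH at C7, and a benzene ring B whose C1' is bonded to the oxygen on C3 of the pyranone ring. Ring B also carries a free OH at C3' and a CH2CH2CO2Me chain at C4'. Its two oxygens are therefore meta (a resorcinol monoether), and the chain is ortho to the hydroxyl and para to the ether oxygen. There is no stereocentre and no configurable double bond, so every selectivity problem is positional or chemoselective. The fragile groups are the methyl ester and the pyranone lactone (both opened by hydroxide or alkoxide), the ortho-hydroxy dihydrocinnamate of ring B (which can close to a six-membered lactone under acid and heat), the enol ether at C3, and the electron-rich ring A, whose methyl ether at O6 must survive the unmasking of O7. The real difficulty is the O3–C1' bond: O3 is an enolic oxygen beside the lactone carbonyl, weakly nucleophilic and ambident with C4, and ring B must be attached with an unambiguous 1,3,4-pattern. The key step exploits the meta relation of the oxygens on C1' and C3' of ring B, which is the oxygen pattern of a cyclohexane-1,3-dione. C1' can thus be offered as the chlorine-bearing β-carbon of a cyclohex-2-enone whose carbonyl is the future C3'–OH and whose α'-carbon (future C4') already carries the chain.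

## Logic of the disconnections

18 from 17. The O7–CH2Ph bond is cut. With O7 masked, O3 is the only acidic oxygen of the coumarin partner in the coupling. The forward step must remove benzyl without touching the O6 methyl ether, the methyl ester, the lactone or the C3=C4 enol ether.

17 from 16. No skeletal bond is cut. Ring B is taken back one oxidation level: one H2 is returned across C5'–C6' and the C3' phenol is written as its keto tautomer with the extra hydrogen on C4'. This turns C1' from an unreactive aryl carbon into an electrophilic β-carbon. The forward step must dehydrogenate a vinylogous ester without hydrolysing it; the stereocentre of 16 disappears.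

16 from 15 and 7 (key disconnection). The O3–C1' bond is cut. Both halves are of comparable size, no metal-mediated aryl–oxygen coupling is needed, and every ring B carbon and substituent is already in 7. The forward step must deliver O3 rather than C4 of the ambident olate of 15, and 7 must carry chlorine on the carbon remote from the chain.

7 from 5 through 6. A tert-butoxycarbonyl group is added back to the chain-bearing carbon, making it quaternary. This is the improvement in precursor design: in 5 and 4 the carbonyl next to the chain is flanked by a fully substituted carbon, so the two carbonyls are sterically distinct when the chloride is introduced. The forward step must remove this group by acid only, because base, hot chloride (Krapcho conditions) or zerovalent palladium would attack the chloroenone.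

5 from 4. The C–Cl bond is exchanged for the enolic C–O bond of a vinylogous acid. The forward step must activate and replace only the oxygen remote from the quaternary carbon.

4 from 3. The ring bond between the future C2' and C1' is cut (retro-Claisen). The ring opens to an acyclic keto triester with two identical chains, so either ester may be attacked. The forward step needs a base that enolises the methyl ketone and does not cleave the non-enolisable β-keto ester.

3 from 1 and two molecules of 2. Both C–C bonds from the quaternary carbon to the chains are cut (retro-Michael), which leads to two bulk chemicals. 1 is preferred to its methyl analogue so that the later ester removal is an acidolysis.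

15 from 13 through 14. The C3–O bond is exchanged for C3–N. The enol is the hydrolysis product of an enamine, and the enamide is what the azlactone route delivers. The forward step must keep the benzyl ether intact in hot aqueous acid.

13 from 9 and 10 through 11 and 12. C3=C4 and O1–C2 of the pyranone ring are cut, giving a salicylaldehyde and a glycine unit that brings C2, C3 and the heteroatom on C3. The forward step is a one-pot condensation and acyl transfer.

9 from 8. The O4–benzyl bond of the aldehyde (O7 of the coumarin) is cut. The forward step relies on the higher acidity of the hydroxyl para to the formyl group over the chelated ortho hydroxyl.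

## Other disconnections considered

Alternative 1: The cut is C4–C4a and O1–C2 of the pyranone ring. It leads back to 4-methoxybenzene-1,3-diol A1 and a masked α-aryloxy formylacetate, methyl 3,3-dimethoxy-2-[(2-oxochroman-7-yl)oxy]propanoate A2, reachable by O-alkylation of 7-hydroxychroman-2-one A4. In the forward key step a strong protic acid would ionise the acetal of A2, the cation would alkylate C6 of A1 (para to one hydroxyl, ortho to the other), and the neighbouring hydroxyl would lactonise to give 7-hydroxy-6-methoxy-3-[(2-oxochroman-7-yl)oxy]coumarin A3. Acidic methanolysis of the saturated lactone of A3 would then give 18.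
- In favour: it needs no protecting group on O7, the ring A pattern follows from the innate reactivity of A1, and the count of about four steps is clearly better than the chosen plan.
- Against: A2 is an aryloxy acetal, the classical substrate for acid-mediated cyclodehydration onto its own aryl ring (ring B), and this intramolecular path competes with the intermolecular alkylation of A1. A1 is also air-sensitive and prone to over-alkylation.
- Comparison: structurally the alternative is equal, since ring B is fixed from the outset. Mechanistically it stakes the synthesis on an intermolecular Friedel–Crafts event beating an intramolecular one, whereas the chosen plan uses a substitution with a single electrophilic carbon. On step economy the alternative is better.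

Alternative 2: The cut is the C4'–CH2 bond together with the aryl ester bond of a dihydrocoumarin. It leads back to 7-acetoxy-3-(3-hydroxyphenoxy)-6-methoxycoumarin A5 and acrylic acid A6. In the forward key step CF3SO3H or polyphosphoric acid would acylate the ring B phenol of A5 with A6 and alkylate the ortho carbon C4', closing the saturated lactone of 7-acetoxy-6-methoxy-3-[(2-oxochroman-7-yl)oxy]coumarin A7. Methanolysis of A7 would open the lactone and remove the acetate in one operation to give 18.
- In favour: ring B starts aromatic, so no dehydrogenation is needed. The one-step endgame is better than the two steps of the chosen plan.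
- Against: A5 still contains the O3–C1' bond, which would have to be made by a copper-mediated coupling at the hindered enol oxygen; the hard bond is moved, not solved. The annulation must also choose C4' over C2' and C6' of ring B and over C5 and C8 of ring A, in a superacid that can also cleave the acetate or induce its Fries shift.
- Comparison: structurally the chosen plan is stronger, because the chain position is built into 7 and is not decided by arene reactivity. Mechanistically the alternative is harsher. On step economy the two are about equal, with the alternative slightly shorter after the coupling.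

Alternative 3: The cut is the C3=C4 bond. It leads back to 5-(tert-butyldimethylsilyloxy)-2-ethenyl-4-methoxyphenyl 2-[(2-oxochroman-7-yl)oxy]prop-2-enoate A8. In the forward key step the second-generation Hoveyda–Grubbs catalyst would load onto the styrene and close onto the 1,1-disubstituted, oxygen-bearing acrylate carbon, giving 7-(tert-butyldimethylsilyloxy)-6-methoxy-3-[(2-oxochroman-7-yl)oxy]coumarin A9 with loss of the two terminal methylene groups. Basic methanol would then remove the silyl group and open the saturated lactone to give 18.
- In favour: the conditions are neutral, no ambident nucleophile is involved, every substituent position is fixed before the ring closes, and deprotection and lactone opening can be combined, which is better than the chosen endgame.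
- Against: A8 is an aryl ester of a 2-aryloxyacrylic acid, both an acylating agent and a Michael acceptor. Its assembly needs a separately made 2-vinylphenol from 8 and a 2-aryloxyacrylic acid from A4, neither of which tolerates hydroxide. Closure onto a 1,1-disubstituted enol-ether alkene is slow and would need a high ruthenium loading.
- Comparison: positional certainty is equal, and the key step is milder than the chosen one. The chosen plan is better in the stability of its intermediates and in cost, and no longer in step count.

Key step: step 8

Assumptions and remarks on the chemistry:
- The connectivity of 7, 15 and 16 was checked atom by atom against the target and needs no correction. The only change of design is that the chain-bearing ring carbon is kept quaternary (tert-butyl ester) until the chloride has been placed.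
- Compounds 4, 5, 6, 7 and 16 are racemic. Their single stereocentre is erased in step 9, so no stereocontrol is required.

## Route

Step 1
Reactants: 1 tert-butyl 3-oxobutanoate (tert-butyl acetoacetate); 2 methyl acrylate
Product: 3 3-tert-butyl 1,5-dimethyl 3-acetylpentane-1,3,5-tricarboxylate
Conditions: 2 (2.3 equiv), DBU (0.2 equiv), MeCN, rt
Reagents that add atoms: none
Why: Base-catalysed double Michael addition of the doubly activated methylene of 1 to the acrylate; the second addition builds the quaternary carbon, and the product is achiral because the two chains are identical.

Step 2
Reactants: 3 3-tert-butyl 1,5-dimethyl 3-acetylpentane-1,3,5-tricarboxylate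
Product: 4 tert-butyl 1-(3-methoxy-3-oxopropyl)-2,4-dioxocyclohexane-1-carboxylate (racemic)
Conditions: KOtBu (2.2 equiv), THF, 0 °C to rt; then cold 1 M HCl
Reagents that add atoms: none
Why: Intramolecular Claisen condensation: the methyl group is the only enolisable position of the ketone, and its enolate attacks one of the two equivalent δ-ester carbonyls (six-membered ring); deprotonation of the resulting 1,3-dione drives the equilibrium away from Dieckmann products, the bulky alkoxide limits deacetylation, and the quaternary stereocentre forms as a racemate.

Step 3
Reactants: 4 tert-butyl 1-(3-methoxy-3-oxopropyl)-2,4-dioxocyclohexane-1-carboxylate (racemic)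
Product: 5 tert-butyl 4-chloro-1-(3-methoxy-3-oxopropyl)-2-oxocyclohex-3-ene-1-carboxylate (racemic)
Conditions: (COCl)2 (1.1 equiv), DMF (cat.), CH2Cl2, 0 °C
Reagents that add atoms: oxalyl chloride, O=C(Cl)C(=O)Cl
Why: Conversion of a vinylogous acid into a vinylogous acid chloride through the Vilsmeier-activated enol; activation and chloride addition–elimination should occur at the oxygen and carbon remote from the quaternary centre, as with 4,4-disubstituted cyclohexane-1,3-diones, which places chlorine on the future C1' of ring B.

Step 4
Reactants: 5 tert-butyl 4-chloro-1-(3-methoxy-3-oxopropyl)-2-oxocyclohex-3-ene-1-carboxylate (racemic)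
Product: 7 methyl 3-(4-chloro-2-oxocyclohex-3-en-1-yl)propanoate (racemic), via 4-chloro-1-(3-methoxy-3-oxopropyl)-2-oxocyclohex-3-ene-1-carboxylic acid 6 (not isolated)
Conditions: CF3CO2H/CH2Cl2 (1:3), rt; concentrate; toluene, 80 °C
Reagents that add atoms: none
Why: Acidolysis of the tert-butyl ester (loss of isobutene) followed by thermal decarboxylation of the β-keto acid through a cyclic transition state; the dienol ketonises to the conjugated chloroenone, the methyl ester and the vinyl chloride are inert to acid, and the new tertiary stereocentre forms without control (racemate).

Step 5
Reactants: 8 2,4-dihydroxy-5-methoxybenzaldehyde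
Product: 9 4-benzyloxy-2-hydroxy-5-methoxybenzaldehyde
Conditions: BnBr (1.0 equiv), NaHCO3 (1.5 equiv), MeCN, 70 °C
Reagents that add atoms: benzyl bromide, BrCc1ccccc1
Why: Williamson etherification; the hydroxyl para to the formyl group is the more acidic and is not hydrogen-bonded, whereas the ortho hydroxyl is chelated to the carbonyl, so a weak base should alkylate only O4.

Step 6
Reactants: 9 4-benzyloxy-2-hydroxy-5-methoxybenzaldehyde; 10 N-acetylglycine
Product: 13 N-(7-benzyloxy-6-methoxy-2-oxo-2H-chromen-3-yl)acetamide, via 2-methyl-1,3-oxazol-5(4H)-one 11 (not isolated), via (Z)-4-(2-acetoxy-4-benzyloxy-5-methoxybenzylidene)-2-methyl-1,3-oxazol-5(4H)-one 12 (not isolated)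
Conditions: NaOAc (3 equiv), Ac2O, 110 °C; then H2O
Reagents that add atoms: none
Why: Erlenmeyer–Plöchl azlactone condensation: acetic anhydride cyclodehydrates 10 to 11, which condenses with the aldehyde of transiently O-acetylated 9 to give 12; acetate-mediated equilibration of the alkene geometry and acyl transfer from the azlactone carbonyl to the ortho oxygen then close the pyranone ring, and the transient O-acetyl group returns as acetic acid.

Step 7
Reactants: 13 N-(7-benzyloxy-6-methoxy-2-oxo-2H-chromen-3-yl)acetamide
Product: 15 7-benzyloxy-3-hydroxy-6-methoxy-2H-chromen-2-one, via 3-amino-7-benzyloxy-6-methoxy-2H-chromen-2-one 14 (not isolated)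
Conditions: 3 M HCl (aq)/1,4-dioxane (1:1), 90 °C, stopped at full conversion
Reagents that add atoms: water, O
Why: Acid hydrolysis of the enamide to the enamine 14, which tautomerises to the imine and is hydrolysed to the 2,3-dioxochroman, isolated as its stable enol 15; the lactone recloses in acid and an aryl benzyl ether should tolerate dilute aqueous acid for the time needed.

Step 8
Reactants: 15 7-benzyloxy-3-hydroxy-6-methoxy-2H-chromen-2-one; 7 methyl 3-(4-chloro-2-oxocyclohex-3-en-1-yl)propanoate (racemic)
Product: 16 methyl 3-[4-(7-benzyloxy-6-methoxy-2-oxochromen-3-yloxy)-2-oxocyclohex-3-en-1-yl]propanoate (racemic)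
Conditions: 7 (1.15 equiv), K2CO3 (1.5 equiv), DMF, rt to 40 °C
Reagents that add atoms: none
Why: Carbonate converts the enol 15 into its potassium 3-olate, whose oxygen adds to the chlorine-bearing β-carbon of 7 (future C1' of ring B), and the resulting enolate expels chloride to give the vinylogous ester 16, an addition–elimination (vinylogous acyl substitution). The closest known reaction type is the displacement of chloride from 3-chlorocyclohex-2-enones by phenoxides and enolates with carbonate in dipolar aprotic solvents. No ring is closed and no stereocentre is formed; the stereocentre of 7 is untouched and stays racemic. The selectivity needed is O3 over C4 attack of the ambident olate: attack through oxygen keeps the conjugated pyranone intact, whereas attack through C4 must pass through a non-aromatic 2,3-dioxochroman and is hindered by the peri hydrogen on C5, and the loosely paired potassium ion in DMF favours the harder oxygen terminus. On the electrophile only the chlorine-bearing carbon is a vinylogous acyl position, and that carbon was fixed in step 3. The benzyl ether removes the only competing phenoxide (O7), and the mild base leaves both esters and the lactone alone.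

Step 9
Reactants: 16 methyl 3-[4-(7-benzyloxy-6-methoxy-2-oxochromen-3-yloxy)-2-oxocyclohex-3-en-1-yl]propanoate (racemic)
Product: 17 methyl 3-[4-(7-benzyloxy-6-methoxy-2-oxochromen-3-yloxy)-2-hydroxyphenyl]propanoate
Conditions: Pd(O2CCF3)2 (5 mol %), 2-(dimethylamino)pyridine (10 mol %), TsOH·H2O (20 mol %), O2 (1 atm), DMSO, 80 °C
Reagents that add atoms: none
Why: Palladium-catalysed aerobic dehydrogenation of a cyclohexenone to a phenol: a divalent palladium enolate forms at the chain-bearing α'-carbon, β-hydride elimination gives the cross-conjugated dienone, which tautomerises to the phenol while O2 reoxidises the palladium hydride; the stereocentre is erased and no substituent can migrate, so only the 1,3,4-pattern can result.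

Step 10
Reactants: 17 methyl 3-[4-(7-benzyloxy-6-methoxy-2-oxochromen-3-yloxy)-2-hydroxyphenyl]propanoate
Product: 18 methyl 3-[2-hydroxy-4-(7-hydroxy-6-methoxy-2-oxochromen-3-yloxy)phenyl]propanoate
Conditions: BCl3 (1 M in CH2Cl2, 3 equiv), pentamethylbenzene (3 equiv), CH2Cl2, −78 °C; then MeOH, aqueous work-up
Reagents that add atoms: none
Why: Lewis-acid debenzylation with a cation scavenger: BCl3 coordinates the benzyl ether oxygen and the benzyl cation is trapped by pentamethylbenzene (Friedel–Crafts alkylation), at a temperature where the aryl methyl ether, the methyl ester, the lactone and the enol ether should stay intact.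

## Compound list

1 | tert-butyl 3-oxobutanoate (tert-butyl acetoacetate) | CC(=O)CC(=O)OC(C)(C)C | starting material
2 | methyl acrylate | C=CC(=O)OC | starting material
3 | 3-tert-butyl 1,5-dimethyl 3-acetylpentane-1,3,5-tricarboxylate (achiral) | CC(=O)C(CCC(=O)OC)(CCC(=O)OC)C(=O)OC(C)(C)C | intermediate
4 | tert-butyl 1-(3-methoxy-3-oxopropyl)-2,4-dioxocyclohexane-1-carboxylate (racemic, drawn as the diketone) | COC(=O)CCC1(C(=O)OC(C)(C)C)CCC(=O)CC1=O | intermediate
5 | tert-butyl 4-chloro-1-(3-methoxy-3-oxopropyl)-2-oxocyclohex-3-ene-1-carboxylate (racemic) | COC(=O)CCC1(C(=O)OC(C)(C)C)CCC(Cl)=CC1=O | intermediate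
6 | 4-chloro-1-(3-methoxy-3-oxopropyl)-2-oxocyclohex-3-ene-1-carboxylic acid (racemic, not isolated) | COC(=O)CCC1(C(=O)O)CCC(Cl)=CC1=O | intermediate
7 | methyl 3-(4-chloro-2-oxocyclohex-3-en-1-yl)propanoate (racemic) | COC(=O)CCC1CCC(Cl)=CC1=O | intermediate
8 | 2,4-dihydroxy-5-methoxybenzaldehyde | COc1cc(C=O)c(O)cc1O | starting material
9 | 4-benzyloxy-2-hydroxy-5-methoxybenzaldehyde | COc1cc(C=O)c(O)cc1OCc2ccccc2 | intermediate
10 | N-acetylglycine | CC(=O)NCC(=O)O | starting material
11 | 2-methyl-1,3-oxazol-5(4H)-one (not isolated) | CC1=NCC(=O)O1 | intermediate
12 | (Z)-4-(2-acetoxy-4-benzyloxy-5-methoxybenzylidene)-2-methyl-1,3-oxazol-5(4H)-one (not isolated) | CC1=N/C(=C\c2cc(OC)c(OCc3ccccc3)cc2OC(C)=O)C(=O)O1 | intermediate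
13 | N-(7-benzyloxy-6-methoxy-2-oxo-2H-chromen-3-yl)acetamide | CC(=O)Nc1cc2cc(OC)c(OCc3ccccc3)cc2oc1=O | intermediate
14 | 3-amino-7-benzyloxy-6-methoxy-2H-chromen-2-one (not isolated) | Nc1cc2cc(OC)c(OCc3ccccc3)cc2oc1=O | intermediate
15 | 7-benzyloxy-3-hydroxy-6-methoxy-2H-chromen-2-one | O=c1oc2cc(OCc3ccccc3)c(OC)cc2cc1O | intermediate
16 | methyl 3-[4-(7-benzyloxy-6-methoxy-2-oxochromen-3-yloxy)-2-oxocyclohex-3-en-1-yl]propanoate (racemic) | COC(=O)CCC1CCC(Oc2cc3cc(OC)c(OCc4ccccc4)cc3oc2=O)=CC1=O | intermediate
17 | methyl 3-[4-(7-benzyloxy-6-methoxy-2-oxochromen-3-yloxy)-2-hydroxyphenyl]propanoate | COC(=O)CCc1ccc(Oc2cc3cc(OC)c(OCc4ccccc4)cc3oc2=O)cc1O | intermediate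
18 | methyl 3-[2-hydroxy-4-(7-hydroxy-6-methoxy-2-oxochromen-3-yloxy)phenyl]propanoate | COC(=O)CCc1ccc(Oc2cc3cc(OC)c(O)cc3oc2=O)cc1O | target

## Step count and least certain steps

Total step count: 10. Longest linear sequence: 7 steps (steps 1, 2, 3, 4, 8, 9, 10); the coumarin branch (steps 5, 6, 7) joins at step 8.

Step 8 (key step). The most likely failure is attack of the ambident olate through C4 instead of O3, or base-induced self-condensation of the chloroenone through its dienolate before substitution is complete. The fallback sets out from 7, which is first treated with DABCO in MeCN to give the vinylammonium salt 1-[4-(3-methoxy-3-oxopropyl)-3-oxocyclohex-1-en-1-yl]-1,4-diazabicyclo[2.2.2]octan-1-ium chloride F1. This cationic, harder electrophile would then be combined with 15 and Et3N in MeCN at rt, where no carbonate is present and charge control should favour the oxygen terminus. The sequence comes back to the route at 16.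

Step 2. The most likely failure is cleavage of the non-enolisable β-keto ester by alkoxide (deacetylation) or loss of one chain by retro-Michael fragmentation, in competition with ring closure. The fallback sets out from 3 and removes the blocking ester first: TsOH·H2O (cat.) in refluxing toluene should give dimethyl 4-acetylheptanedioate F2; NaOMe in refluxing MeOH then closes the ring to methyl 3-(2,4-dioxocyclohexyl)propanoate F3; and (COCl)2 with catalytic DMF gives the chloroenone, with chromatographic removal of the regioisomer that this less biased dione can form. The sequence comes back to the route at 7 and bypasses 4, 5 and 6.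

Step 7. The most likely failure is partial loss of the benzyl ether during prolonged heating in aqueous acid, or stalling at the enamine stage. The fallback sets out from 9 and avoids hot acid: Horner–Wadsworth–Emmons olefination with methyl 2-(tert-butyldimethylsilyloxy)-2-(dimethoxyphosphoryl)acetate and LiN(SiMe3)2 (2.1 equiv, THF, −78 °C to rt) should give methyl (Z)-3-(4-benzyloxy-2-hydroxy-5-methoxyphenyl)-2-(tert-butyldimethylsilyloxy)prop-2-enoate F4. Either alkene geometry converges, because desilylation with Bu4NF/AcOH releases the arylpyruvate, which lactonises onto the ortho hydroxyl with catalytic TsOH in warm toluene. The sequence comes back to the route at 15 and bypasses 13 and 14.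

Step 9. The most likely failure is hydrolytic cleavage of the vinylogous ester by the acid and the water formed under the aerobic conditions, or slow palladation at the substituted α'-carbon. Partial lactonisation of the new phenol onto the methyl ester would be reversed by an acidic methanol work-up. The fallback sets out from 16: soft enolisation with Me3SiOTf and Et3N (CH2Cl2, 0 °C) should give methyl 3-[4-(7-benzyloxy-6-methoxy-2-oxochromen-3-yloxy)-2-(trimethylsilyloxy)cyclohexa-1,3-dien-1-yl]propanoate F5 (its linear dienol ether isomer would converge). Dehydrogenation of the diene with DDQ in toluene at rt then gives methyl 3-[4-(7-benzyloxy-6-methoxy-2-oxochromen-3-yloxy)-2-(trimethylsilyloxy)phenyl]propanoate F6, whose silyl ether is cleaved in a mildly acidic aqueous work-up. The sequence comes back to the route at 17.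

Step 10. The most likely failure is loss of the O6 methyl group through a boron chelate formed once O7 is free, or benzylation of ring B if scavenging is incomplete. The fallback sets out from 17 and uses hydrogenolysis (Pd/C, H2 at 1 atm, EtOAc, rt, stopped at one equivalent of uptake so that C3=C4 of the pyranone ring is not reduced). It arrives directly at 18 and makes no new compound (F0).

## Further compounds

F1 | step 8 | 1-[4-(3-methoxy-3-oxopropyl)-3-oxocyclohex-1-en-1-yl]-1,4-diazabicyclo[2.2.2]octan-1-ium chloride (racemic) | COC(=O)CCC1CCC(=CC1=O)[N+]23CCN(CC2)CC3.[Cl-]
F2 | step 2 | dimethyl 4-acetylheptanedioate | CC(=O)C(CCC(=O)OC)CCC(=O)OC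
F3 | step 2 | methyl 3-(2,4-dioxocyclohexyl)propanoate (racemic) | COC(=O)CCC1CCC(=O)CC1=O
F4 | step 7 | methyl (Z)-3-(4-benzyloxy-2-hydroxy-5-methoxyphenyl)-2-(tert-butyldimethylsilyloxy)prop-2-enoate | COC(=O)/C(O[Si](C)(C)C(C)(C)C)=C/c1cc(OC)c(OCc2ccccc2)cc1O
F5 | step 9 | methyl 3-[4-(7-benzyloxy-6-methoxy-2-oxochromen-3-yloxy)-2-(trimethylsilyloxy)cyclohexa-1,3-dien-1-yl]propanoate | COC(=O)CCC1=C(O[Si](C)(C)C)C=C(Oc2cc3cc(OC)c(OCc4ccccc4)cc3oc2=O)CC1
F6 | step 9 | methyl 3-[4-(7-benzyloxy-6-methoxy-2-oxochromen-3-yloxy)-2-(trimethylsilyloxy)phenyl]propanoate | COC(=O)CCc1ccc(Oc2cc3cc(OC)c(OCc4ccccc4)cc3oc2=O)cc1O[Si](C)(C)C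
F0 | step 10 | none | none
A1 | alternative 1 | 4-methoxybenzene-1,3-diol (4-methoxyresorcinol) | COc1ccc(O)cc1O
A2 | alternative 1 | methyl 3,3-dimethoxy-2-[(2-oxochroman-7-yl)oxy]propanoate (racemic) | COC(OC)C(Oc1ccc2CCC(=O)Oc2c1)C(=O)OC
A3 | alternative 1 | 7-hydroxy-6-methoxy-3-[(2-oxochroman-7-yl)oxy]coumarin | COc1cc2cc(Oc3ccc4CCC(=O)Oc4c3)c(=O)oc2cc1O
A4 | alternative 1 | 7-hydroxychroman-2-one | O=C1CCc2ccc(O)cc2O1
A5 | alternative 2 | 7-acetoxy-3-(3-hydroxyphenoxy)-6-methoxycoumarin | COc1cc2cc(Oc3cccc(O)c3)c(=O)oc2cc1OC(C)=O
A6 | alternative 2 | acrylic acid | C=CC(=O)O
A7 | alternative 2 | 7-acetoxy-6-methoxy-3-[(2-oxochroman-7-yl)oxy]coumarin | COc1cc2cc(Oc3ccc4CCC(=O)Oc4c3)c(=O)oc2cc1OC(C)=O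
A8 | alternative 3 | 5-(tert-butyldimethylsilyloxy)-2-ethenyl-4-methoxyphenyl 2-[(2-oxochroman-7-yl)oxy]prop-2-enoate | C=Cc1cc(OC)c(O[Si](C)(C)C(C)(C)C)cc1OC(=O)C(=C)Oc1ccc2CCC(=O)Oc2c1
A9 | alternative 3 | 7-(tert-butyldimethylsilyloxy)-6-methoxy-3-[(2-oxochroman-7-yl)oxy]coumarin | COc1cc2cc(Oc3ccc4CCC(=O)Oc4c3)c(=O)oc2cc1O[Si](C)(C)C(C)(C)C
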